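**Amounts known.** The teal flask levels off near 0.0127 M of product, the mean of its flat readings. Taken one to one, that is less than the 0.037 M of coupling partner charged.

in all of them: substrate 0.050 M

| flask | coupling partner | free catalyst | remark | time |
|---|---|---|---|---|
| teal | 0.037 M | 0.25 mM | run made earlier |  |
| north-east | 0.0550 M | 0.25 mM |  | 40 min |
| west | 0.0550 M | 0.50 mM |  | 40 min |
| south-east | 0.0550 M | 1.0 mM |  | 40 min |

- teal (time / min: product / %): 1.50: 12; 5.00: 25; 8.00: 26; 12.0: 25; 20.0: 25; 25.0: 26

(readings scatter by 1.5 percentage points)

- what was read earlier has a scatter of 1.5 percentage points, one standard deviation
- "hardly changes" means that all values lie within two and a half points (for a concentration: within two and a half percent of the largest)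
- no earlier run changes the charge of free catalyst; that part of a forecast is a guess

- [product] at the end for north-east, west, south-east, in this order
- how the row runs (hardly changes / rises, then falls / falls, then rises / falls all the way / rises all the way)

**Working time.** The first teal reading gives a product rate r of 0.00400 M min⁻¹. The plateau divided by r gives a working time of 3.17 min, which ends before the second reading at 5.00 min. This reckoning supposes that the catalyst makes product at a steady r while partner lasts, and that the remaining partner decays at first order. The working time is then the logarithm of one plus k·c(coupling partner)/r, divided by k.

**Going round.** As a first answer, the 0.0243 M of partner not found as product is lost over the working time, with a mean c(coupling partner) of half the charge. That gives 0.414 min⁻¹. Put back into the relation, it gives the loss constant k_loss, the first-order rate constant of partner decay, as 0.496 min⁻¹. A further round gives 0.542 min⁻¹, a smaller step, so the rounds have not closed, and k_loss is kept as a rough estimate from the first round.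

**Two ways.** For north-east, the first way keeps teal's share of partner turned into product, 34.3%, and gives 0.0189 M. The second way runs the race with k_loss and gives 0.0166 M, which is lower. A constant share needs a product curve that slows along with the partner. Fitted to the first reading and the plateau, that curve gives 22.4% at 5.00 min, while the flask read 25% with a scatter of 1.5 percentage points. This leans against the share, though it does not prove the point, so the race is the reckoning kept.

**Own row.** The race ends north-east after 4.15 min, well inside 40 min. Guessing that r follows the catalyst charge, twice the rate gives west 0.0239 M, so this row rises.

**Forecast, flask.** The forecast gives 0.017 M, 0.017 M and 0.017 M, a row that hardly changes, on the ground “A catalyst does not shift an equilibrium”. The flasks give 0.0164 M, 0.0242 M and 0.0325 M: the row rises all the way.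

    coupling partner → decomposed reagent (k = 0.410 min⁻¹)
    coupling partner + free catalyst → catalyst intermediate A (k = 2100 M⁻¹ min⁻¹)
    catalyst intermediate B → by-product + catalyst intermediate C (k = 680 min⁻¹)
    substrate + catalyst intermediate A ⇌ catalyst intermediate B (K = 33.0 M⁻¹, k = 570 M⁻¹ min⁻¹)
    catalyst intermediate C → free catalyst + product (k = 1200 min⁻¹)

**Partner's race.** With k_loss, north-east reckons to 0.0166 M against the simulated 0.0164 M, and south-east reckons to 0.0321 M against the simulated 0.0325 M. At 1.14 min in north-east, coupling partner has a half-life of 1.7 min on the path to decomposed reagent and 4.9 min on the path with free catalyst to catalyst intermediate A, so the decay is faster. At 40.0 min, north-east keeps 0% of this limiting reagent, and holds 0.0386 M of decomposed reagent beside 0.0164 M of product.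

The numbers in the tables stem from a simulated flask on assumed constants; the scatter is artificial.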